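(The data come from a simulation for substances that don't exist, and the scatter is random.)

Count the nucleophile.

| flask | starting material | first nucleophile | second nucleophile | protic impurity | remark | time |
|---|---|---|---|---|---|---|
| amber | 16 mM | 9.6 mM | 9.6 mM | 0.32 mM | the very flask that is asked about, followed so far |  |
| violet | 32 mM | 9.6 mM | 9.6 mM | 0.32 mM | run made earlier |  |
| flask | 16 mM | 9.60 mM | 9.60 mM | 0.320 mM |  | 20 h |

| run | time / h | target / % | solvolysis product / % | starting material / % | intermediate / % | other capture product / % |
|---|---|---|---|---|---|---|
| amber | 0.333 | 1.5 | 0.9 | 93.8 | 1.1 | 1.2 |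
| amber | 1.00 | 1.6 | 0.7 | 87.4 | 2.1 | 6.3 |
| amber | 2.00 | 3.4 | 2.5 | 76.9 | 1.2 | 14.0 |
| amber | 3.00 | 5.5 | 3.6 | 69.2 | 2.2 | 20.1 |
| amber | 4.00 | 7.9 | 4.2 | 60.1 | 1.8 | 24.2 |
| violet | 4.00 | 7.8 | 5.3 | 60.1 | 2.7 | 23.2 |
| violet | 8.00 | 14.9 | 13.0 | 37.9 | 3.4 | 28.8 |
| violet | 12.0 | 20.6 | 21.2 | 23.8 | 3.3 | 30.2 |
| violet | 15.0 | 21.6 | 28.5 | 16.7 | 2.8 | 29.5 |
| violet | 20.0 | 22.9 | 35.8 | 8.5 | 1.2 | 29.9 |

(scatter of a reading: 0.5 percentage points)

- the species in which most of what was charged as starting material, at 20 h sits (other capture product / solvolysis product / starting material / intermediate / target)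
- the largest share itself, whichever of these holds it, in percent of the starting material charged

Suppose one molecule of second nucleophile goes into each other capture product; the first nucleophile has the same charge, so the number below stands either way. The balance of second nucleophile, charged below the starting material, then gives a single number:

roof = c(second nucleophile) / c(starting material) = 9.60 mM / 16 mM = 60.0%

This roof, the charge ratio, is the largest share of other capture product that the charges allow. In violet the same ratio is 30.0%, and the readings there stand at 30.2% and 29.9% at 12.0 h and 20.0 h, so violet's readings lie at its roof within their scatter.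

One number is not enough for amber, though: its roof still has to be reached by supply. Starting material reads 60.1% in amber and 60.1% in violet at 4.00 h, so violet's reading of 8.5% at 20.0 h is carried over to amber, and 91.5% is reckoned as consumed. Of the target, solvolysis product and other capture product read in amber at 4.00 h, other capture product holds 66.7%:

supply = 91.5% × 66.7% = 61.0%

Supply only just matches the roof, and the capture share should sink as the nucleophile thins. The estimate is therefore other capture product, below 60.0%.

The forecast said other capture product at 54%, range 49% to 59%, holding that “the products are set by competition for the intermediate”.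

The flask gives other capture product at 52.3%.

    starting material + protic impurity → quenched substrate (k = 191 L mol⁻¹ h⁻¹)
    first nucleophile → decomposed reagent (k = 0.0171 h⁻¹)
    starting material → intermediate (k = 0.120 h⁻¹)
    second nucleophile + intermediate → other capture product (k = 547 L mol⁻¹ h⁻¹)
    first nucleophile + intermediate → target (k = 128 L mol⁻¹ h⁻¹)
    intermediate → solvolysis product (k = 0.685 h⁻¹)

That fills 87.2% of the roof. In the flask at 20.0 h, second nucleophile, the limiting reagent of this product, stands at 12.8% of its charge, and 60.0% × (1 − 12.8%) = 52.3%.

A neighbour charged with 2.4 mM of second nucleophile has a roof of 15.0%, under the 61.0% of supply reckoned for amber, so its roof should fill. At 20.0 h that neighbour gives 14.9% other capture product with 0.871% of its charge of second nucleophile left, and solvolysis product leads at 37.1%.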